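**Retrosynthetic overview**
- Feature: ring B (C1, C2, C3, C4, C4a, C8a) carries one substituent, at C2, and ring A (C5 to C8, oxygen at C5 and C8) is mirror-symmetric. C1 and C4 are therefore equivalent acyl carbons, and C2=C3 with the C1' chain can arrive as one terminal alkyne.
- Disconnections: (a) the two phenols come from the 5,8-dimethyl ether 23 by oxidative demethylation and two-electron reduction. (b) Cutting C1–C2 and C3–C4 gives the (R)-propargylic butyrate 21 and the phthaloylcobalt metallacycle 11, made from 3,6-dimethoxybenzocyclobutene-1,2-dione 8.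
- Ring order: ring A is bought in 1. A four-membered ring is fused on by aryne [2+2] and oxidised to the dione, cobalt opens it to a five-membered metallacycle, and ring B closes last, directly as the quinone.
- C1' is set on the acyclic ynone 18 by asymmetric transfer hydrogenation. The metallacycle is activated without silver (dimethylglyoxime/pyridine ligand set, CoCl2·6H2O), because silver salts isomerise propargylic esters and metalate terminal alkynes.

Key step: step 11

Remark: atom numbers are those of the 1,4-naphthoquinone (chain at C2, carbinol carbon C1'). The naphthazarin tautomers of 25 interconvert rapidly, so 25 is drawn with the chain on the quinone ring, as in the target SMILES.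

**Step 1**
Reactants: 1 2-bromo-1,4-dimethoxybenzene; 2 1,1-diethoxyethene
Product: 5 3,6-dimethoxybenzocyclobutenone (2,5-dimethoxybicyclo[4.2.0]octa-1,3,5-trien-7-one), via 3,6-dimethoxybenzyne 3 (not isolated), via diethyl acetal 4 (not isolated)
Conditions: NaNH2 (2.5 equiv), 2 (2 equiv), THF, reflux; then 1 M HCl, THF, rt
Reagents that add atoms: water, O
Why: Elimination–addition aryne chemistry, in which amide removes H3 (flanked by Br and OMe), bromide leaves, the symmetric aryne 3 undergoes the known polar stepwise [2+2] cycloaddition with the electron-rich ketene acetal to a single regioisomer, and dilute acid then hydrolyses acetal 4 without opening the four-membered ring.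

**Step 2**
Reactants: 5 3,6-dimethoxybenzocyclobutenone
Product: 7 2,2-dibromo-3,6-dimethoxybenzocyclobutenone (8,8-dibromo-2,5-dimethoxybicyclo[4.2.0]octa-1,3,5-trien-7-one), via monobromide 6 (not isolated)
Conditions: NBS (2.2 equiv), (PhCO2)2 (5 mol %), CCl4 or PhCF3, reflux, sunlamp
Reagents that add atoms: N-bromosuccinimide, O=C1CCC(=O)N1Br
Why: Wohl–Ziegler radical bromination, which should take both benzylic hydrogens of the ring CH2 because the acyl group lowers the nucleophilicity of ring A and a non-polar medium with an initiator keeps ionic ring bromination slow.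

**Step 3**
Reactants: 7 2,2-dibromo-3,6-dimethoxybenzocyclobutenone
Product: 8 3,6-dimethoxybenzocyclobutene-1,2-dione
Conditions: AgOCOCF3 (2.2 equiv), MeCN/H2O 4:1, 60 °C
Reagents that add atoms: water, O
Why: Silver-assisted solvolysis of a benzylic geminal dibromide, in which the ortho-methoxy group stabilises the bromocarbenium ion, water captures it, and loss of the second bromide leaves the carbonyl group.

**Step 4**
Reactants: 8 3,6-dimethoxybenzocyclobutene-1,2-dione; 9 chlorotris(triphenylphosphine)cobalt, ClCo(PPh3)3
Product: 10 chlorobis(triphenylphosphine)(3,6-dimethoxyphthaloyl)cobalt (five-membered ring Co–C(=O)–C(aryl)–C(aryl)–C(=O))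
Conditions: PhCl, rt to 50 °C, Ar
Reagents that add atoms: none
Why: Oxidative addition of monovalent cobalt into the strained CO–CO bond, a known reaction of benzocyclobutenediones driven by release of ring strain, gives the isolable trivalent-cobalt diacyl metallacycle with loss of one phosphine.

**Step 5**
Reactants: 10 chlorobis(triphenylphosphine)(3,6-dimethoxyphthaloyl)cobalt
Product: 11 chloro(dimethylglyoxime)(pyridine)(3,6-dimethoxyphthaloyl)cobalt (octahedral; neutral N,N-chelating dimethylglyoxime in the plane of the metallacycle, Cl and pyridine axial)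
Conditions: dimethylglyoxime (1.1 equiv), pyridine, rt
Reagents that add atoms: dimethylglyoxime, CC(=NO)C(C)=NO; pyridine, c1ccncc1
Why: Ligand substitution, in which the chelating dioxime and pyridine displace both phosphines to give the known saturated phthaloylcobalt complex that reacts with alkynes under mild Lewis-acid assistance, and removing PPh3 here keeps it from adding to the quinone later.

**Step 6**
Reactants: 12 4-methylpent-3-enoic acid
Product: 14 N-methoxy-N,4-dimethylpent-3-enamide, via acyl imidazolide 13 (not isolated)
Conditions: CDI (1.1 equiv), CH2Cl2, 0 °C to rt; then MeNHOMe·HCl (1.2 equiv), rt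
Reagents that add atoms: N,O-dimethylhydroxylamine hydrochloride, CNOC.Cl
Why: Amide coupling through the acyl imidazolide, run without strong base or acid so that the β,γ-alkene should stay out of conjugation.

**Step 7**
Reactants: 14 N-methoxy-N,4-dimethylpent-3-enamide; 15 trimethylsilylacetylene
Product: 18 6-methyl-1-(trimethylsilyl)hept-5-en-1-yn-3-one, via lithium trimethylsilylacetylide 16 (not isolated), via lithium hemiaminal adduct 17 (not isolated)
Conditions: 15 (1.3 equiv), n-BuLi (1.25 equiv), THF, −78 °C; 14, −78 to −20 °C; inverse quench into cold 1 M HCl/Et2O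
Reagents that add atoms: none
Why: Weinreb ketone synthesis, in which the weakly basic acetylide adds once, the chelated adduct 17 holds until work-up, and the cold acidic quench protonates the released hydroxylamine before it can add to the ynone.

**Step 8**
Reactants: 18 6-methyl-1-(trimethylsilyl)hept-5-en-1-yn-3-one
Product: 19 (R)-6-methyl-1-(trimethylsilyl)hept-5-en-1-yn-3-ol
Conditions: Ru[(R,R)-TsNCHPhCHPhNH](η6-p-cymene) (1 mol %), i-PrOH (0.1 M), rt, Ar
Reagents that add atoms: none
Why: Noyori asymmetric transfer hydrogenation of an α,β-acetylenic ketone, in which the alkynyl group takes the place beside the η6-arene that aryl takes in aryl ketones, so the (R,R) catalyst should deliver hydride to the face giving the (R) carbinol, while the base-free medium leaves alkyne, alkene and alkene position alone and avoids the isomerisation-prone 4-methylpent-3-enal altogether.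

**Step 9**
Reactants: 19 (R)-6-methyl-1-(trimethylsilyl)hept-5-en-1-yn-3-ol
Product: 20 (R)-6-methylhept-5-en-1-yn-3-ol
Conditions: K2CO3 (0.2 equiv), MeOH, 0 °C to rt; careful concentration (volatile)
Reagents that add atoms: none
Why: Base-catalysed methanolysis of the C(sp)–Si bond (protiodesilylation), which does not touch the carbinol centre.

**Step 10**
Reactants: 20 (R)-6-methylhept-5-en-1-yn-3-ol
Product: 21 (R)-6-methylhept-5-en-1-yn-3-yl butanoate
Conditions: (n-PrCO)2O (1.3 equiv), Et3N (1.5 equiv), DMAP (5 mol %), CH2Cl2, 0 °C to rt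
Reagents that add atoms: butyric anhydride, CCCC(=O)OC(=O)CCC
Why: DMAP-catalysed O-acylation, which forms the acyl–oxygen bond only and leaves the C–O bond of the stereocentre intact, so the (R) configuration is retained.

**Step 11**
Reactants: 11 chloro(dimethylglyoxime)(pyridine)(3,6-dimethoxyphthaloyl)cobalt; 21 (R)-6-methylhept-5-en-1-yn-3-yl butanoate
Product: 23 butylshikonin 5,8-dimethyl ether ((R)-1-(5,8-dimethoxy-1,4-dioxo-1,4-dihydronaphthalen-2-yl)-4-methylpent-3-en-1-yl butanoate), via seven-membered acylvinylcobaltacycle 22 (not isolated)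
Conditions: 21 (1.2 equiv), CoCl2·6H2O (1 equiv), ClCH2CH2Cl, 60 °C, Ar; then air, filtration through silica
Reagents that add atoms: none
Why: CoCl2·6H2O takes pyridine off the saturated trivalent-cobalt diacyl complex 11, the terminal alkyne of 21 binds at the freed site and inserts into one Co–acyl bond (first new C–C bond) to give the seven-membered cobaltacycle 22 (drawn with cobalt on C2; the other orientation converges), and C–C reductive elimination forms the second bond and releases monovalent cobalt. The closest known reaction type is this very one, the naphthoquinone synthesis from phthaloylcobalt complexes of benzocyclobutenediones with internal or terminal alkynes, a formal [4+2] of the C1–C8a–C4a–C4 diacyl unit with C2≡C3. Ring B closes by that reductive elimination, a contraction from seven ring atoms including cobalt to six carbons, and it arrives at the quinone oxidation level without an external oxidant. No stereocentre is made, since C1' is a spectator whose C–O and C–H bonds are untouched, and the released pyridine is held by CoCl2 so that no free base can enolise the new quinone toward C1'. Regioselectivity is not required because the mirror symmetry of the 3,6-dimethoxyphthaloyl unit makes both alkyne orientations give 23, and chemoselectivity over the trisubstituted C3'=C4' alkene follows from the stronger binding and faster insertion of the unhindered alkyne. Silver-free activation is used because silver salts convert secondary propargylic esters into allenyl esters by [3,3] shift and metalate terminal alkynes, either of which would cost substrate or configuration.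

**Step 12**
Reactants: 23 butylshikonin 5,8-dimethyl ether
Product: 25 butylshikonin ((R)-1-(5,8-dihydroxy-1,4-dioxo-1,4-dihydronaphthalen-2-yl)-4-methylpent-3-en-1-yl butanoate), via diquinone 24 (not isolated)
Conditions: AgO (4 equiv), 6 M HNO3, 1,4-dioxane, 0 °C to rt, 10 min; then CHCl3/H2O, Na2S2O4 (1.0 equiv), 0 °C, 5 min
Reagents that add atoms: water, O
Why: Oxidative demethylation of a hydroquinone dimethyl ether with AgO/HNO3 (aryl–oxygen cleavage, water as oxygen source), known for 5,8-dimethoxy-1,4-naphthoquinones bearing an acyloxyalkenyl chain, should give the strongly oxidising tetraone 24, which one equivalent of dithionite reduces by two electrons to the naphthazarin while any over-reduced material is re-oxidised by remaining 24, so that C1' and its ester are not disturbed.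

**Compound list**
1 | 2-bromo-1,4-dimethoxybenzene | COc1ccc(OC)c(Br)c1 | starting material
2 | 1,1-diethoxyethene | C=C(OCC)OCC | starting material
3 | 3,6-dimethoxybenzyne | COC1=CC=C(OC)C#C1 | intermediate
4 | 3,6-dimethoxybenzocyclobutenone diethyl acetal | CCOC1(OCC)Cc2c(OC)ccc(OC)c21 | intermediate
5 | 3,6-dimethoxybenzocyclobutenone | COc1ccc(OC)c2c1CC2=O | intermediate
6 | 2-bromo-3,6-dimethoxybenzocyclobutenone (racemic) | COc1ccc(OC)c2c1C(Br)C2=O | intermediate
7 | 2,2-dibromo-3,6-dimethoxybenzocyclobutenone | COc1ccc(OC)c2c1C(Br)(Br)C2=O | intermediate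
8 | 3,6-dimethoxybenzocyclobutene-1,2-dione | COc1ccc(OC)c2c1C(=O)C2=O | intermediate
9 | chlorotris(triphenylphosphine)cobalt | Cl[Co-3]([P+](c1ccccc1)(c1ccccc1)c1ccccc1)([P+](c1ccccc1)(c1ccccc1)c1ccccc1)[P+](c1ccccc1)(c1ccccc1)c1ccccc1 | starting material
10 | chlorobis(triphenylphosphine)(3,6-dimethoxyphthaloyl)cobalt | COc1ccc(OC)c2c1C(=O)[Co-2](Cl)([P+](c1ccccc1)(c1ccccc1)c1ccccc1)([P+](c1ccccc1)(c1ccccc1)c1ccccc1)C2=O | intermediate
11 | chloro(dimethylglyoxime)(pyridine)(3,6-dimethoxyphthaloyl)cobalt | COc1ccc(OC)c2c1C(=O)[Co-3]3(Cl)([n+]4ccccc4)([N+](O)=C(C)C(C)=[N+]3O)C2=O | intermediate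
12 | 4-methylpent-3-enoic acid | CC(C)=CCC(=O)O | starting material
13 | 1-(imidazol-1-yl)-4-methylpent-3-en-1-one | CC(C)=CCC(=O)n1ccnc1 | intermediate
14 | N-methoxy-N,4-dimethylpent-3-enamide | CON(C)C(=O)CC=C(C)C | intermediate
15 | trimethylsilylacetylene | C#C[Si](C)(C)C | starting material
16 | lithium trimethylsilylacetylide | [Li+].[C-]#C[Si](C)(C)C | intermediate
17 | lithium alkoxide of the acetylide–Weinreb amide adduct | [Li+].CON(C)C([O-])(CC=C(C)C)C#C[Si](C)(C)C | intermediate
18 | 6-methyl-1-(trimethylsilyl)hept-5-en-1-yn-3-one | CC(C)=CCC(=O)C#C[Si](C)(C)C | intermediate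
19 | (R)-6-methyl-1-(trimethylsilyl)hept-5-en-1-yn-3-ol | O[C@H](CC=C(C)C)C#C[Si](C)(C)C | intermediate
20 | (R)-6-methylhept-5-en-1-yn-3-ol | O[C@H](CC=C(C)C)C#C | intermediate
21 | (R)-6-methylhept-5-en-1-yn-3-yl butanoate | CCCC(=O)O[C@H](CC=C(C)C)C#C | intermediate
22 | seven-membered acyl(vinyl)cobaltacycle, chloro(dimethylglyoxime) ligand set, (R) at C1' | CCCC(=O)O[C@H](CC=C(C)C)C1=CC(=O)c2c(OC)ccc(OC)c2C(=O)[Co-2]13(Cl)[N+](O)=C(C)C(C)=[N+]3O | intermediate
23 | butylshikonin 5,8-dimethyl ether, (R) | CCCC(=O)O[C@H](CC=C(C)C)C1=CC(=O)c2c(OC)ccc(OC)c2C1=O | intermediate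
24 | (R)-4-methyl-1-(1,4,5,8-tetraoxo-1,4,5,8-tetrahydronaphthalen-2-yl)pent-3-en-1-yl butanoate | CCCC(=O)O[C@H](CC=C(C)C)C1=CC(=O)C2=C(C1=O)C(=O)C=CC2=O | intermediate
25 | butylshikonin, (R) | CCCC(=O)O[C@H](CC=C(C)C)C1=CC(=O)c2c(O)ccc(O)c2C1=O | target

**Total step count:** 12
**Longest linear sequence:** 7 steps (steps 1–5, 11, 12; the alkyne arm, steps 6–10, 11, 12, is equally long)

**Steps most likely to fail**

**Step 12.**
- What may go wrong: ring A of 23 is electron-poor, so its oxidation may be slow. The trisubstituted alkene may then be attacked by the oxidant, nitric acid may solvolyse the butyrate, and over-reduction may expel the butyrate.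
- Fallback: the methyl ethers are exchanged for silyl ethers before the metal is introduced. The end game then becomes a fluoride deprotection, and no oxidant meets the side chain.
- It sets out from 8. BBr3 in CH2Cl2 (−78 to 0 °C, chelation-assisted cleavage of the ortho-carbonyl ethers) should give 3,6-dihydroxybenzocyclobutene-1,2-dione F1.
- TBSCl and imidazole in DMF give 3,6-bis(tert-butyldimethylsilyloxy)benzocyclobutene-1,2-dione F2.
- Compound 9 inserts as in step 4 to give chlorobis(triphenylphosphine)[3,6-bis(tert-butyldimethylsilyloxy)phthaloyl]cobalt F3.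
- Dimethylglyoxime in pyridine gives chloro(dimethylglyoxime)(pyridine)[3,6-bis(tert-butyldimethylsilyloxy)phthaloyl]cobalt F4.
- Annulation of F4 with 21 under the conditions of step 11 gives 5,8-bis-O-(tert-butyldimethylsilyl)butylshikonin F5.
- HF·pyridine buffered with pyridine in THF at 0 °C frees both peri phenols and comes back to the route at 25.

**Step 11.**
- What may go wrong: alkyne insertion may be slower than cobalt-induced oligomerisation of the terminal alkyne. The Lewis acid may also ionise the propargylic C–O bond.
- Fallback: ring B is built by Dötz benzannulation instead of by the cobalt metallacycle. It sets out from 1 and 21.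
- Bromine–lithium exchange on 1 (n-BuLi, Et2O, −78 °C), addition to Cr(CO)6 and O-methylation with Me3OBF4 give pentacarbonyl[(2,5-dimethoxyphenyl)(methoxy)carbene]chromium F6.
- Warming F6 with 21 in THF at 50 °C joins the carbene carbon, the alkyne, one CO and the free ortho position of the arene. This gives, as its Cr(CO)3 complex, (R)-1-(1-hydroxy-4,5,8-trimethoxynaphthalen-2-yl)-4-methylpent-3-en-1-yl butanoate F7, with the chain beside the hydroxyl group.
- (NH4)2Ce(NO3)6 in aqueous MeCN at 0 °C removes the metal and oxidises the p-methoxyphenol ring. The sequence comes back to the route at 23.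

**Step 2.**
- What may go wrong: electrophilic bromination of the electron-rich ring A may outrun the radical chain at the benzylic CH2.
- Fallback: the second oxygen is brought in with the cycloaddition partner, so that no bromine source meets ring A. It sets out from 1.
- Lithium 2,2,6,6-tetramethylpiperidide in THF (−78 °C to rt) raises aryne 3 in the presence of commercial tris(trimethylsilyloxy)ethene. Its [2+2] cycloaddition, of the ketene silyl acetal type, gives 3,6-dimethoxy-1,1,2-tris(trimethylsilyloxy)benzocyclobutene F8.
- Dilute HCl in THF gives racemic 2-hydroxy-3,6-dimethoxybenzocyclobutenone F9.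
- Dess–Martin periodinane in CH2Cl2 oxidises the carbinol and comes back to the route at 8, replacing steps 1 to 3.

**Further compounds**
F1 | step 12 | 3,6-dihydroxybenzocyclobutene-1,2-dione | Oc1ccc(O)c2c1C(=O)C2=O
F2 | step 12 | 3,6-bis(tert-butyldimethylsilyloxy)benzocyclobutene-1,2-dione | CC(C)(C)[Si](C)(C)Oc1ccc(O[Si](C)(C)C(C)(C)C)c2c1C(=O)C2=O
F3 | step 12 | chlorobis(triphenylphosphine)[3,6-bis(tert-butyldimethylsilyloxy)phthaloyl]cobalt | CC(C)(C)[Si](C)(C)Oc1ccc(O[Si](C)(C)C(C)(C)C)c2c1C(=O)[Co-2](Cl)([P+](c1ccccc1)(c1ccccc1)c1ccccc1)([P+](c1ccccc1)(c1ccccc1)c1ccccc1)C2=O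
F4 | step 12 | chloro(dimethylglyoxime)(pyridine)[3,6-bis(tert-butyldimethylsilyloxy)phthaloyl]cobalt | CC(C)(C)[Si](C)(C)Oc1ccc(O[Si](C)(C)C(C)(C)C)c2c1C(=O)[Co-3]3(Cl)([n+]4ccccc4)([N+](O)=C(C)C(C)=[N+]3O)C2=O
F5 | step 12 | 5,8-bis-O-(tert-butyldimethylsilyl)butylshikonin, (R) | CCCC(=O)O[C@H](CC=C(C)C)C1=CC(=O)c2c(O[Si](C)(C)C(C)(C)C)ccc(O[Si](C)(C)C(C)(C)C)c2C1=O
F6 | step 11 | pentacarbonyl[(2,5-dimethoxyphenyl)(methoxy)carbene]chromium | COC(=[Cr])c1cc(OC)ccc1OC.[C-]#[O+].[C-]#[O+].[C-]#[O+].[C-]#[O+].[C-]#[O+]
F7 | step 11 | (R)-1-(1-hydroxy-4,5,8-trimethoxynaphthalen-2-yl)-4-methylpent-3-en-1-yl butanoate | CCCC(=O)O[C@H](CC=C(C)C)c1cc(OC)c2c(OC)ccc(OC)c2c1O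
F8 | step 2 | 3,6-dimethoxy-1,1,2-tris(trimethylsilyloxy)benzocyclobutene (racemic) | COc1ccc(OC)c2c1C(O[Si](C)(C)C)C2(O[Si](C)(C)C)O[Si](C)(C)C
F9 | step 2 | 2-hydroxy-3,6-dimethoxybenzocyclobutenone (racemic) | COc1ccc(OC)c2c1C(O)C2=O
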